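**Retrosynthetic overview**
1. Target 21 ⇐ C3–O bond: singlet-oxygen ene reaction on 6-methyl-3,4-dihydro-2H-pyran 19, which sets the tertiary alcohol trans to Br and moves the C=C to the exocyclic position.
2. Pyran ring (formed second) ⇐ ring C–O bonds: (S)-epoxide 17 of prenyl ketone 16, bromide opening with inversion, hemiketal, dehydration.
3. 16 ⇐ C-prenylation of the silyl enol ether of methyl ketone 13 (the epimeric carbon made here is erased in the dihydropyran).
4. trans-Diequatorial bromochloride 13 ⇐ ring epoxide 10 (C–O bonds as stereochemical template) by HBr opening and a 1,2-bromine-shift chlorination (new step).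
5. Ketone 9 ⇐ Wittig homologation of (S)-aldehyde 3 ⇐ organocatalytic Diels–Alder of isoprene and acrolein (cyclohexene ring formed first).

Assumption: the (5R) enantiomer of the first-generation MacMillan imidazolidinone is taken to give (S)-3; if the sense proves opposite, the (5S) catalyst is used and nothing else changes.

**Route**

Step 1
Reactants: 1 isoprene; 2 acrolein
Product: 3 (1S)-4-methylcyclohex-3-ene-1-carbaldehyde
Conditions: (5R)-5-benzyl-2,2,3-trimethylimidazolidin-4-one hydrochloride (10 mol%), MeCN/H2O 95:5, 23 °C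
Reagents that add atoms: none
Why: Iminium-catalysed Diels–Alder reaction; the acrolein iminium ion reacts with isoprene with "para" regioselectivity and the benzyl group of the catalyst shields one face, which sets the ring stereocentre (about 90% ee, upgraded when diastereomers are removed after step 4).

Step 2
Reactants: 4 ethyl vinyl ether; 5 triphenylphosphine hydrobromide
Product: 6 (1-ethoxyethyl)triphenylphosphonium bromide
Conditions: CH2Cl2, 0 → 23 °C
Reagents that add atoms: none
Why: Markovnikov addition across the enol ether (protonation to the oxocarbenium ion, capture by PPh3), the usual way to α-alkoxyalkyl phosphonium salts; no stereocentre is formed.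

Step 3
Reactants: 3 (1S)-4-methylcyclohex-3-ene-1-carbaldehyde; 6 (1-ethoxyethyl)triphenylphosphonium bromide
Product: 9 1-[(1S)-4-methylcyclohex-3-en-1-yl]propan-2-one, via ylide 7 (not isolated), via enol ether 8 (not isolated)
Conditions: KN(SiMe3)2, THF, −78 °C; then 3, −78 → 0 °C; then 1 M HCl, THF/H2O, 0 °C
Reagents that add atoms: water, O
Why: Wittig olefination with an α-alkoxy ylide gives the enol ether of the one-carbon-homologated methyl ketone, which dilute acid hydrolyses; the non-stabilised ylide adds at −78 °C faster than it enolises the aldehyde, so the ring stereocentre is kept.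

Step 4
Reactants: 9 1-[(1S)-4-methylcyclohex-3-en-1-yl]propan-2-one
Product: 10 1-[(1R,3S,6S)-6-methyl-7-oxabicyclo[4.1.0]heptan-3-yl]propan-2-one
Conditions: Shi ketone (1,2:4,5-di-O-isopropylidene-β-D-erythro-2,3-hexodiulo-2,6-pyranose, 30 mol%), KHSO5 (as 2KHSO5·KHSO4·K2SO4), K2CO3, Bu4NHSO4, MeCN/CH2(OMe)2/aq. Na2B4O7 buffer (pH 10.5), 0 °C
Reagents that add atoms: potassium peroxymonosulfate KHSO5, [K+].[O-]S(=O)(=O)OO
Why: Shi asymmetric epoxidation (chiral dioxirane, spiro transition state) of the trisubstituted ring alkene is catalyst-controlled and puts oxygen on the face anti to the side chain (methyl cis to the side chain; expected dr about 9:1, the minor epoxide and the one from the minor enantiomer of 9 are removed by chromatography).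

Step 5
Reactants: 10 1-[(1R,3S,6S)-6-methyl-7-oxabicyclo[4.1.0]heptan-3-yl]propan-2-one
Product: 13 1-[(1R,3S,4S)-3-bromo-4-chloro-4-methylcyclohexyl]propan-2-one, via bromohydrin 11 (not isolated), via chlorosulfite 12 (not isolated)
Conditions: HBr (1.05 equiv, Et2O solution), CH2Cl2, −78 °C; then pyridine, SOCl2, −40 → 0 °C
Reagents that add atoms: hydrogen bromide, Br; thionyl chloride, ClS(Cl)=O
Why: Proposed new method: a one-flask change of a trisubstituted epoxide into the trans-diequatorial vicinal bromochloride that direct BrCl addition to the alkene gives only as the minor isomer (the diaxial Fürst–Plattner adduct dominates there); HBr opens 10 at the tertiary carbon (Markovnikov, trans-diaxial) to bromohydrin 11, SOCl2 turns the axial secondary OH into chlorosulfite 12, its ionisation is assisted by the anti-periplanar tertiary C–Br bond so that bromine shifts to C3 with inversion (bromonium ion on the face syn to the side chain, opposite to the former epoxide oxygen), and chloride then adds anti at the tertiary carbon C4, which gives Br cis and Cl trans to the side chain; the closest known reaction types are the anchimerically assisted substitution of β-bromo alcohols through bromonium ions and the Ph3PCl2 deoxydichlorination of epoxides.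

Step 6
Reactants: 13 1-[(1R,3S,4S)-3-bromo-4-chloro-4-methylcyclohexyl]propan-2-one
Product: 14 ({(1Z)-1-[(1S,3S,4S)-3-bromo-4-chloro-4-methylcyclohexyl]prop-1-en-2-yl}oxy)(trimethyl)silane
Conditions: Me3SiCl, NaI, NEt3, MeCN, 23 °C
Reagents that add atoms: chlorotrimethylsilane, C[Si](C)(C)Cl
Why: Thermodynamic silyl enol ether formation (Me3SiI made in the flask, amine base) favours the more substituted internal Z enol ether (about 9:1 over the terminal isomer); no stereocentre is touched and the equatorial halides resist E2 under these weakly basic conditions.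

Step 7
Reactants: 14 ({(1Z)-1-[(1S,3S,4S)-3-bromo-4-chloro-4-methylcyclohexyl]prop-1-en-2-yl}oxy)(trimethyl)silane; 15 1-bromo-3-methylbut-2-ene (prenyl bromide)
Product: 16 (3RS)-3-[(1S,3S,4S)-3-bromo-4-chloro-4-methylcyclohexyl]-6-methylhept-5-en-2-one
Conditions: ZnBr2 (15 mol%), CH2Cl2, −40 → 0 °C
Reagents that add atoms: none
Why: ZnBr2-catalysed SN1-type α-allylation of a silyl enol ether (Reetz-type alkylation), in which the enol carbon attacks the primary end of the prenyl cation; the new stereocentre at C3 forms as a mixture, which is harmless because this carbon becomes sp2 in step 9.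

Step 8
Reactants: 16 (3RS)-3-[(1S,3S,4S)-3-bromo-4-chloro-4-methylcyclohexyl]-6-methylhept-5-en-2-one
Product: 17 (3RS)-3-[(1S,3S,4S)-3-bromo-4-chloro-4-methylcyclohexyl]-4-[(2S)-3,3-dimethyloxiran-2-yl]butan-2-one
Conditions: ent-Shi ketone (the L-fructose-derived enantiomer of the step 4 catalyst, 30 mol%), KHSO5 (as 2KHSO5·KHSO4·K2SO4), K2CO3, Bu4NHSO4, MeCN/CH2(OMe)2/aq. Na2B4O7 buffer (pH 10.5), 0 °C
Reagents that add atoms: potassium peroxymonosulfate KHSO5, [K+].[O-]S(=O)(=O)OO
Why: Shi asymmetric epoxidation with the enantiomeric ketone sets the (S)-epoxide at the only remaining alkene by reagent control, independent of the epimeric centre next to the ketone.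

Step 9
Reactants: 17 (3RS)-3-[(1S,3S,4S)-3-bromo-4-chloro-4-methylcyclohexyl]-4-[(2S)-3,3-dimethyloxiran-2-yl]butan-2-one
Product: 19 (3R)-3-bromo-5-[(1S,3S,4S)-3-bromo-4-chloro-4-methylcyclohexyl]-2,2,6-trimethyl-3,4-dihydro-2H-pyran, via bromo hemiketal 18 (not isolated)
Conditions: Li2NiBr4, THF, 0 → 23 °C; aq. work-up; then pyridinium p-toluenesulfonate (10 mol%), 4 Å molecular sieves, CH2Cl2, 40 °C
Reagents that add atoms: dilithium tetrabromonickelate Li2NiBr4, [Li+].[Li+].Br[Ni-2](Br)(Br)Br
Why: SN2 opening of the epoxide by the soft bromide of Li2NiBr4 at the less substituted carbon inverts it to the (R)-bromide, the freed tertiary alcohol closes onto the ketone (hemiketal 18, new ring C–O bond), and acid-catalysed dehydration under thermodynamic control gives the tetrasubstituted endocyclic enol ether, which forms the pyran ring and erases the epimeric centre.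

Step 10
Reactants: 19 (3R)-3-bromo-5-[(1S,3S,4S)-3-bromo-4-chloro-4-methylcyclohexyl]-2,2,6-trimethyl-3,4-dihydro-2H-pyran
Product: 21 (3S,5R)-5-bromo-3-[(1S,3S,4S)-3-bromo-4-chloro-4-methylcyclohexyl]-6,6-dimethyl-2-methylideneoxan-3-ol, via hydroperoxide 20 (not isolated)
Conditions: O2, 5,10,15,20-tetraphenylporphyrin (1 mol%), visible light, CH2Cl2, −78 °C; then PPh3, −78 → 23 °C
Reagents that add atoms: dioxygen, O=O
Why: Schenck ene reaction of singlet oxygen with the tetrasubstituted enol ether, in which oxygen bonds to the β-carbon by axial attack on the half-chair face anti to the pseudo-axial 2-methyl group (trans to the equatorial Br) while a hydrogen of the 6-methyl group is abstracted; this sets the tertiary C–O stereocentre (S) and places the double bond exocyclic, and PPh3 reduces the hydroperoxide to the alcohol.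

**Compound list**
1 | isoprene (2-methylbuta-1,3-diene) | C=CC(C)=C | starting material
2 | acrolein (prop-2-enal) | C=CC=O | starting material
3 | (1S)-4-methylcyclohex-3-ene-1-carbaldehyde | O=C[C@H]1CCC(C)=CC1 | intermediate
4 | ethyl vinyl ether | C=COCC | starting material
5 | triphenylphosphine hydrobromide | [Br-].[PH+](c1ccccc1)(c1ccccc1)c1ccccc1 | starting material
6 | (1-ethoxyethyl)triphenylphosphonium bromide | CCOC(C)[P+](c1ccccc1)(c1ccccc1)c1ccccc1.[Br-] | intermediate
7 | (1-ethoxyethylidene)triphenylphosphorane (ylide) | CCOC(C)=P(c1ccccc1)(c1ccccc1)c1ccccc1 | intermediate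
8 | (4S)-4-(2-ethoxyprop-1-en-1-yl)-1-methylcyclohex-1-ene (E/Z mixture) | CCOC(C)=C[C@H]1CCC(C)=CC1 | intermediate
9 | 1-[(1S)-4-methylcyclohex-3-en-1-yl]propan-2-one | CC(=O)C[C@H]1CCC(C)=CC1 | intermediate
10 | 1-[(1R,3S,6S)-6-methyl-7-oxabicyclo[4.1.0]heptan-3-yl]propan-2-one (epoxide oxygen anti to the side chain) | CC(=O)C[C@H]1CC[C@]2(C)O[C@@H]2C1 | intermediate
11 | 1-[(1S,3R,4R)-4-bromo-3-hydroxy-4-methylcyclohexyl]propan-2-one (trans-diaxial bromohydrin) | CC(=O)C[C@H]1CC[C@@](C)(Br)[C@H](O)C1 | intermediate
12 | (1R,2R,5S)-2-bromo-2-methyl-5-(2-oxopropyl)cyclohexyl chlorosulfite | CC(=O)C[C@H]1CC[C@@](C)(Br)[C@H](OS(Cl)=O)C1 | intermediate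
13 | 1-[(1R,3S,4S)-3-bromo-4-chloro-4-methylcyclohexyl]propan-2-one | CC(=O)C[C@H]1CC[C@](C)(Cl)[C@@H](Br)C1 | intermediate
14 | ({(1Z)-1-[(1S,3S,4S)-3-bromo-4-chloro-4-methylcyclohexyl]prop-1-en-2-yl}oxy)(trimethyl)silane | C/C(O[Si](C)(C)C)=C/[C@H]1CC[C@](C)(Cl)[C@@H](Br)C1 | intermediate
15 | 1-bromo-3-methylbut-2-ene (prenyl bromide) | CC(C)=CCBr | starting material
16 | (3RS)-3-[(1S,3S,4S)-3-bromo-4-chloro-4-methylcyclohexyl]-6-methylhept-5-en-2-one | CC(=O)C(CC=C(C)C)[C@H]1CC[C@](C)(Cl)[C@@H](Br)C1 | intermediate
17 | (3RS)-3-[(1S,3S,4S)-3-bromo-4-chloro-4-methylcyclohexyl]-4-[(2S)-3,3-dimethyloxiran-2-yl]butan-2-one | CC(=O)C(C[C@@H]1OC1(C)C)[C@H]2CC[C@](C)(Cl)[C@@H](Br)C2 | intermediate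
18 | (5R)-5-bromo-3-[(1S,3S,4S)-3-bromo-4-chloro-4-methylcyclohexyl]-2,6,6-trimethyloxan-2-ol (mixture at C2 and C3) | CC1(O)OC(C)(C)[C@H](Br)CC1[C@H]2CC[C@](C)(Cl)[C@@H](Br)C2 | intermediate
19 | (3R)-3-bromo-5-[(1S,3S,4S)-3-bromo-4-chloro-4-methylcyclohexyl]-2,2,6-trimethyl-3,4-dihydro-2H-pyran | CC1=C([C@H]2CC[C@](C)(Cl)[C@@H](Br)C2)C[C@@H](Br)C(C)(C)O1 | intermediate
20 | (3S,5R)-5-bromo-3-[(1S,3S,4S)-3-bromo-4-chloro-4-methylcyclohexyl]-6,6-dimethyl-2-methylideneoxan-3-yl hydroperoxide | C=C1OC(C)(C)[C@H](Br)C[C@]1(OO)[C@H]1CC[C@](C)(Cl)[C@@H](Br)C1 | intermediate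
21 | (3S,5R)-5-bromo-3-[(1S,3S,4S)-3-bromo-4-chloro-4-methylcyclohexyl]-6,6-dimethyl-2-methylideneoxan-3-ol | C=C1OC(C)(C)[C@H](Br)C[C@]1(O)[C@H]1CC[C@](C)(Cl)[C@@H](Br)C1 | target

**Step count**
Total step count: 10. Longest linear sequence: 9 (steps 1 and 3 to 10; step 2 makes the Wittig salt).

**Three steps most likely to fail, each with a fallback**

Step 5 (the proposed new step). Risks are chloride capture at the secondary carbon, loss of Br+ from the bromonium ion, and E1 elimination. The fallback uses known chemistry, sets out from 9 and comes back at 13. BrCl, made from N-bromosuccinimide and BnEt3NCl in CH2Cl2 at −78 °C, is added directly across the ring alkene of 9. Anti addition with chloride at the tertiary carbon gives two trans adducts: the trans-diaxial isomer 1-[(1R,3R,4R)-3-bromo-4-chloro-4-methylcyclohexyl]propan-2-one F1 as the major product and 13 as the minor one. They are separated by chromatography (preparative HPLC if needed) and 13 goes on into step 6.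

Step 7 (C-prenylation, including the regiochemistry fixed in step 6). Risks are alkylation through the terminal enol ether, attack at the tertiary end of the prenyl cation, and ionisation of the tertiary chloride by ZnBr2. The fallback sets out from 13 and comes back at 16, bypassing 14. Acid-mediated α-methylenation on the more substituted α-carbon (paraformaldehyde, i-Pr2NH·CF3CO2H, THF, 60 °C) gives the enone 3-[(1S,3S,4S)-3-bromo-4-chloro-4-methylcyclohexyl]but-3-en-2-one F2. Conjugate addition of the cuprate made from 2-methylprop-1-enylmagnesium bromide and CuI (Me3SiCl, THF, −78 °C), then mild acid work-up, gives 16 with the prenyl group built from the other polarity.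

Step 10 (singlet-oxygen ene reaction). Risks are dioxetane formation with cleavage of the enol ether and low facial selectivity. The fallback sets out from 19 and comes back at 21. OsO4-catalysed dihydroxylation (OsO4 cat., N-methylmorpholine N-oxide, acetone/H2O, 0 °C) of the enol ether from the same face gives the hydroxy hemiketal (3S,5R)-5-bromo-3-[(1S,3S,4S)-3-bromo-4-chloro-4-methylcyclohexyl]-2,6,6-trimethyloxane-2,3-diol F3. Acid-catalysed dehydration of the hemiketal (pyridinium p-toluenesulfonate, 4 Å molecular sieves, CH2Cl2) can only give the exocyclic enol ether, because C3 is quaternary, and so delivers 21.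

**Further compounds**
F1 | step 5 | 1-[(1R,3R,4R)-3-bromo-4-chloro-4-methylcyclohexyl]propan-2-one | CC(=O)C[C@H]1CC[C@@](C)(Cl)[C@H](Br)C1
F2 | step 7 | 3-[(1S,3S,4S)-3-bromo-4-chloro-4-methylcyclohexyl]but-3-en-2-one | CC(=O)C(=C)[C@H]1CC[C@](C)(Cl)[C@@H](Br)C1
F3 | step 10 | (3S,5R)-5-bromo-3-[(1S,3S,4S)-3-bromo-4-chloro-4-methylcyclohexyl]-2,6,6-trimethyloxane-2,3-diol | CC1(O)OC(C)(C)[C@H](Br)C[C@]1(O)[C@H]2CC[C@](C)(Cl)[C@@H](Br)C2
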